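The readings were generated by integration for substances that don't exist.

Watch the L.

| setting | ochre | flask |
|---|---|---|
| E | 5 mM | 5.0 mM |
| L | 4.5 mM | 4.50 mM |
| remark | the very flask that is asked about, followed so far |  |
| time |  | 30 min |

- ochre (time / min: E / %, X / %): 0.200: 47.9, 45.0; 0.417: 36.9, 58.6; 1.00: 27.9, 68.7; 2.50: 25.3, 73.8

(each reading ± 1 percentage point)

* the E standing at 30 min, as a percentage of the E charged
* the X standing at 30 min, as a percentage of the E charged
* the G standing at 30 min, as a percentage of the E charged

- what was read earlier has a scatter of 1 percentage point, one standard deviation
- reactions considered so far: E + L -> X + J; L + X <-> G + J; L + G -> Z; 2 L -> Q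

You want to know where this flask stops, so follow what its L buys. My first answer is one L for each E, which would leave E at 10.0%. The ochre readings refuse that, so go round once more.

Take the run in slow motion. At 0.200 min, E stands at 47.9% and X at 45.0%, so 7.10% of the E charged is read as sitting in G or Z. By 2.50 min that gap reads 0.900%, while E has reached 25.3%. Treat that last reading as the stop, and put it back into the L balance:

L price = 4.5 mM / (E turned by 2.50 min) = 1.20

This is the mM of L spent for each mM of E turned, a reading with the scatter of E in it. At that price, the reading at 1.00 min leaves about 0.157 mM of L still to spend, less than the 4.5 mM charged. My own figures for 30 min are therefore E near 25.3% and X near 74.7%.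

The forecast gives E 24.5%, X 74.8% and G 0.2%, saying “everything should be frozen”.

The flask gives E 25.4%, X 74.2% and G 0%, so the forecast stands. The answer for X moved by 5 points at L charges of 4.11 mM and 4.91 mM.

    E + L → X + J (k = 36.0 /M/s)
    L + X ⇌ G + J (K = 0.610, k = 83.0 /M/s)
    L + G → Z (k = 2.00 /M/s)
    2 L → Q (k = 6.90 /M/s)

In this flask, half of the turnover of two L into Q was done by 2.11 s, earlier than the 0.0801 min for E + L into X + J. At 3.00 min, L stood at 0.0652% of its charge, and at the asked time L, the limiting reagent, stands at 0% against 25% for E, which makes the price paid 1.21.

Now take the neighbour flask charged with 1.8 mM of L, all else as in this flask: at 1.20, E should stop near 70.1%. The computed neighbour flask has E 66.4% and X 33.6% with L at 0% of its charge, a price of 1.07, lower than the price read from the ochre run.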